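**Plan**

- Retrosynthesis: the macrolide is opened at C1–C2 (benzylic CH2 to ring-alkene carbon); the C10 bromide and C11 carbinol go back to a (10S,11S)-epoxide; the ester is cut at C15–O. The chain is cut at C12–C13 together with the C10=C11 alkene (ketal Claisen) and at C10–C11 (Grignard addition). The ring is cut at C7–C8 together with C6–Br (bromonium 1,2-shift) and at C2–C8 (alkylzinc addition to 2-methylcyclohexenone).
- Enabling feature: in the six-membered carbocycle the tetrasubstituted C2=C3 alkene has C2 next to quaternary C7, so a C2 ketone has α-hydrogens only at C3 and gives a single enol triflate. C1 is a CH2 on the hydroxybenzoate ring and can carry boron, so C1–C2 is a benzylboron/alkenyl triflate bond.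
- Forward: the carbocycle is present from the start (carbinol made in one operation from the allyl ether and the enone through the dialkylzinc, then bromoketone, C3 methylation, enol triflate). The chain is grown linearly from C8 to C15. The arene is attached as the C15 ester only after the peroxide step, because KHSO5 would oxidise the C–B bond. The 16-membered ring is closed by the Suzuki coupling; epoxide opening and desilylation finish.
- Stereochemistry: the C2 carbinol is set by catalytic asymmetric alkylzinc addition and relayed to C6 and C7 (both S) by the anti bromonium semipinacol shift. C14 (S) comes from CBS reduction. C10/C11 come from reagent-controlled Shi epoxidation (10S,11S) and invertive bromide opening at C10, giving (6S,7S,10R,11S,14S) in the target.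

Key step: step 18

Numbering used in the text: C1 benzylic CH2; C2=C3 ring alkene (methyl on C3); C4, C5 ring CH2; C6 CHBr; C7 quaternary (methyl); C8, C9 CH2; C10 CHBr; C11 tertiary carbinol (methyl); C12, C13 CH2; C14 carbinol; C15 CMe2–O (ester).
Abbreviations: TBS = tert-butyldimethylsilyl, TIPS = triisopropylsilyl, Tf = trifluoromethanesulfonyl, Bpin = 4,4,5,5-tetramethyl-1,3,2-dioxaborolan-2-yl.
Assumption: the antipode of the bis(sulfonamide) diol ligand (from trans-cyclohexane-1,2-diamine and camphor-10-sulfonyl chloride) is taken that directs the alkyl group to the carbonyl face giving (1S)-5; both antipodes are accessible.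

**Route**

Step 1
Reactants: 1 allyloxy(tert-butyl)dimethylsilane; 2 2-methylcyclohex-2-en-1-one
Product: 5 (1S)-1-[3-(tert-butyldimethylsilyloxy)propyl]-2-methylcyclohex-2-en-1-ol, via alkyldiethylborane 3 (not isolated), via dialkylzinc 4 (not isolated)
Conditions: 1 (4 equiv relative to 2), Et2BH (from BH3·SMe2 and BEt3), Et2O, 0 °C to rt; Et2Zn (2 equiv), neat, 0 °C to rt; volatiles removed in vacuo; residue in toluene added to 2, Ti(OiPr)4 (1.2 equiv), bis(sulfonamide) diol ligand (10 mol%), toluene/hexanes, rt; aqueous NH4Cl work-up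
Reagents that add atoms: none
Why: Anti-Markovnikov hydroboration and boron–zinc exchange give the functionalised dialkylzinc (two molecules of 1 per zinc, of which one alkyl group is transferred and the other leaves as the propyl silyl ether on work-up), and its Ti(OiPr)4/bis(sulfonamide) diol-catalysed asymmetric 1,2-addition to the 2-substituted cyclic enone, established for 2-methylcyclohexenone with oxygenated alkylzinc reagents, sets the (S)-carbinol at C2 through the carbonyl face selected by the ligand antipode.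

Step 2
Reactants: 5 (1S)-1-[3-(tert-butyldimethylsilyloxy)propyl]-2-methylcyclohex-2-en-1-ol
Product: 6 (2S,3S)-3-bromo-2-[3-(tert-butyldimethylsilyloxy)propyl]-2-methylcyclohexan-1-one
Conditions: NBS, CH2Cl2, −40 to 0 °C, dark
Reagents that add atoms: N-bromosuccinimide, BrN1C(=O)CCC1=O
Why: Halonium-triggered semipinacol rearrangement of a tertiary allylic alcohol, the bromine counterpart of the Lewis-acid epoxy alcohol rearrangement known for these 1-alkyl-2-methylcyclohexenols: the bromonium ion on the face syn to the hydroxyl is opened at C7 by suprafacial 1,2-shift of the antiperiplanar C2–C8 bond, so the chain arrives on C7 anti to bromine, the carbinol stereocentre is converted into the (6S,7S) pair and C2 becomes the ketone.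

Step 3
Reactants: 6 (2S,3S)-3-bromo-2-[3-(tert-butyldimethylsilyloxy)propyl]-2-methylcyclohexan-1-one
Product: 8 (2S,3S)-3-bromo-2-[3-(tert-butyldimethylsilyloxy)propyl]-2,6-dimethylcyclohexan-1-one (both epimers at the new methyl-bearing carbon), via lithium enolate 7 (not isolated)
Conditions: LiN(iPr)2 (1.05 equiv), THF, −78 °C; MeI, DMPU, −78 to −20 °C
Reagents that add atoms: iodomethane, CI
Why: Kinetic enolate alkylation in which the quaternary C7 leaves C3 as the only enolisable position, the non-nucleophilic base avoids carbonyl addition and Grob-type fragmentation with the C6 bromide, and the configuration of the new methyl-bearing carbon is irrelevant because C3 becomes sp2 in the next step.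

Step 4
Reactants: 8 (2S,3S)-3-bromo-2-[3-(tert-butyldimethylsilyloxy)propyl]-2,6-dimethylcyclohexan-1-one
Product: 10 (5S,6S)-5-bromo-6-[3-(tert-butyldimethylsilyloxy)propyl]-2,6-dimethylcyclohex-1-en-1-yl trifluoromethanesulfonate, via potassium enolate 9 (not isolated)
Conditions: KN(SiMe3)2, THF, −78 °C; PhNTf2, −78 to 0 °C
Reagents that add atoms: N-phenylbis(trifluoromethanesulfonimide), O=S(=O)(N(c1ccccc1)S(=O)(=O)C(F)(F)F)C(F)(F)F
Why: O-Sulfonylation of the only possible enolate with N-phenyltriflimide gives the tetrasubstituted C2=C3 enol triflate as a single regioisomer, as is routine for 2,2,6-trisubstituted cyclohexanones.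

Step 5
Reactants: 10 (5S,6S)-5-bromo-6-[3-(tert-butyldimethylsilyloxy)propyl]-2,6-dimethylcyclohex-1-en-1-yl trifluoromethanesulfonate
Product: 11 (5S,6S)-5-bromo-6-(3-hydroxypropyl)-2,6-dimethylcyclohex-1-en-1-yl trifluoromethanesulfonate
Conditions: HF·pyridine, pyridine, THF, 0 °C to rt
Reagents that add atoms: none
Why: Fluoride-mediated cleavage of the primary silyl ether under mildly acidic conditions leaves the enol triflate and the neopentyl secondary bromide untouched.

Step 6
Reactants: 11 (5S,6S)-5-bromo-6-(3-hydroxypropyl)-2,6-dimethylcyclohex-1-en-1-yl trifluoromethanesulfonate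
Product: 12 (5S,6S)-5-bromo-2,6-dimethyl-6-(3-oxopropyl)cyclohex-1-en-1-yl trifluoromethanesulfonate
Conditions: Dess–Martin periodinane, CH2Cl2, 0 °C to rt
Reagents that add atoms: none
Why: Dess–Martin oxidation takes the primary alcohol to the C10 aldehyde under neutral conditions that do not affect triflate or bromide.

Step 7
Reactants: 12 (5S,6S)-5-bromo-2,6-dimethyl-6-(3-oxopropyl)cyclohex-1-en-1-yl trifluoromethanesulfonate
Product: 13 (5S,6S)-5-bromo-6-(3-hydroxy-4-methylpent-4-en-1-yl)-2,6-dimethylcyclohex-1-en-1-yl trifluoromethanesulfonate (both C10 carbinol epimers)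
Conditions: CH2=C(Me)MgBr, THF, −78 °C
Reagents that add atoms: isopropenylmagnesium bromide, CC(=C)[Mg]Br
Why: Grignard 1,2-addition to the aldehyde at low temperature is tolerated by enol triflates and hindered alkyl bromides, and the C10 carbinol may form as both epimers because C10 becomes sp2 in step 9.

Step 8
Reactants: 14 3-hydroxy-3-methylbutan-2-one
Product: 15 3,3-dimethoxy-2-methylbutan-2-ol
Conditions: HC(OMe)3, MeOH, TsOH (cat.), rt
Reagents that add atoms: trimethyl orthoformate, COC(OC)OC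
Why: Acid-catalysed ketalisation with the orthoformate as water scavenger converts the ketone into its dimethyl ketal while the tertiary alcohol stays free.

Step 9
Reactants: 13 (5S,6S)-5-bromo-6-(3-hydroxy-4-methylpent-4-en-1-yl)-2,6-dimethylcyclohex-1-en-1-yl trifluoromethanesulfonate; 15 3,3-dimethoxy-2-methylbutan-2-ol
Product: 17 (5S,6S)-5-bromo-6-[(3E)-8-hydroxy-4,8-dimethyl-7-oxonon-3-en-1-yl]-2,6-dimethylcyclohex-1-en-1-yl trifluoromethanesulfonate, via allyl vinyl ether 16 (not isolated)
Conditions: 15 (5 equiv), 2,4-dinitrophenol (cat.), toluene, 110 °C, MeOH distilled off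
Reagents that add atoms: none
Why: Ketal Claisen rearrangement in which acid-catalysed alcohol exchange and loss of methanol give the allyl vinyl ether, whose chair [3,3]-sigmatropic shift with the C9 substituent equatorial forms C12–C13 and the E-configured trisubstituted C10=C11 alkene and releases the C14 ketone next to the C15 tertiary alcohol.

Step 10
Reactants: 17 (5S,6S)-5-bromo-6-[(3E)-8-hydroxy-4,8-dimethyl-7-oxonon-3-en-1-yl]-2,6-dimethylcyclohex-1-en-1-yl trifluoromethanesulfonate
Product: 18 (5S,6S)-5-bromo-6-[(3E,7S)-7,8-dihydroxy-4,8-dimethylnon-3-en-1-yl]-2,6-dimethylcyclohex-1-en-1-yl trifluoromethanesulfonate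
Conditions: (R)-2-methyl-CBS-oxazaborolidine, catecholborane (2.5 equiv), toluene, −78 °C; MeOH, aqueous work-up
Reagents that add atoms: none
Why: Corey–Bakshi–Shibata reduction in which the (R)-oxazaborolidine distinguishes the bulky C15 carbinol carbon from the C13 methylene and delivers hydride to the ketone face giving the (14S)-alcohol, while catecholborane at low temperature does not hydroborate the trisubstituted alkene.

Step 11
Reactants: 18 (5S,6S)-5-bromo-6-[(3E,7S)-7,8-dihydroxy-4,8-dimethylnon-3-en-1-yl]-2,6-dimethylcyclohex-1-en-1-yl trifluoromethanesulfonate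
Product: 19 (5S,6S)-5-bromo-6-[(3E,7S)-7-(tert-butyldimethylsilyloxy)-8-hydroxy-4,8-dimethylnon-3-en-1-yl]-2,6-dimethylcyclohex-1-en-1-yl trifluoromethanesulfonate
Conditions: TBSOTf (1.05 equiv), 2,6-lutidine, CH2Cl2, −78 °C
Reagents that add atoms: tert-butyldimethylsilyl trifluoromethanesulfonate, CC(C)(C)[Si](C)(C)OS(=O)(=O)C(F)(F)F
Why: Silylation with one equivalent of the silyl triflate at low temperature is selective on steric grounds for the secondary C14 hydroxyl over the tertiary C15 hydroxyl.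

Step 12
Reactants: 19 (5S,6S)-5-bromo-6-[(3E,7S)-7-(tert-butyldimethylsilyloxy)-8-hydroxy-4,8-dimethylnon-3-en-1-yl]-2,6-dimethylcyclohex-1-en-1-yl trifluoromethanesulfonate
Product: 20 (5S,6S)-5-bromo-6-{2-[(2S,3S)-3-[(3S)-3-(tert-butyldimethylsilyloxy)-4-hydroxy-4-methylpentyl]-3-methyloxiran-2-yl]ethyl}-2,6-dimethylcyclohex-1-en-1-yl trifluoromethanesulfonate
Conditions: ent-Shi ketone (L-fructose-derived diacetonide ketone, 30 mol%), KHSO5 (Oxone), K2CO3, Bu4NHSO4, MeCN/dimethoxymethane/aqueous buffer pH 10.5, 0 °C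
Reagents that add atoms: potassium peroxymonosulfate, [K+].[O-]S(=O)(=O)OO
Why: Shi asymmetric epoxidation in which the chiral dioxirane attacks the electron-rich trisubstituted C10=C11 alkene through the spiro transition state on the face that gives the (10S,11S)-epoxide under reagent control, while the electron-poor tetrasubstituted enol triflate alkene does not react.

Step 13
Reactants: 21 methyl 4-hydroxy-3-methylbenzoate
Product: 22 methyl 3-methyl-4-(triisopropylsilyloxy)benzoate
Conditions: TIPSCl, imidazole, DMF, rt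
Reagents that add atoms: chlorotriisopropylsilane, CC(C)[Si](Cl)(C(C)C)C(C)C
Why: Imidazole-promoted silylation protects the phenol as a bulky silyl ether that withstands radical bromination, borylation and the aqueous carbonate of the key step.

Step 14
Reactants: 22 methyl 3-methyl-4-(triisopropylsilyloxy)benzoate
Product: 23 methyl 3-(bromomethyl)-4-(triisopropylsilyloxy)benzoate
Conditions: NBS, AIBN (cat.), PhCF3, 80 °C
Reagents that add atoms: N-bromosuccinimide, BrN1C(=O)CCC1=O
Why: Wohl–Ziegler radical bromination functionalises the only benzylic C–H position, and the non-polar radical conditions disfavour ring bromination of the silyloxy arene.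

Step 15
Reactants: 23 methyl 3-(bromomethyl)-4-(triisopropylsilyloxy)benzoate; 24 bis(pinacolato)diboron
Product: 25 methyl 3-[(4,4,5,5-tetramethyl-1,3,2-dioxaborolan-2-yl)methyl]-4-(triisopropylsilyloxy)benzoate
Conditions: PdCl2(dppf) (cat.), KOAc, dioxane, 80 °C
Reagents that add atoms: none
Why: Miyaura borylation of a benzylic bromide proceeds by fast oxidative addition and acetate-assisted transmetalation with the diboron, and the weak base prevents onward coupling of the benzylic boronate.

Step 16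
Reactants: 25 methyl 3-[(4,4,5,5-tetramethyl-1,3,2-dioxaborolan-2-yl)methyl]-4-(triisopropylsilyloxy)benzoate
Product: 26 3-[(4,4,5,5-tetramethyl-1,3,2-dioxaborolan-2-yl)methyl]-4-(triisopropylsilyloxy)benzoic acid
Conditions: Me3SnOH, 1,2-dichloroethane, 70 °C; dilute HCl work-up
Reagents that add atoms: trimethyltin hydroxide, C[Sn](C)(C)O
Why: Trimethyltin hydroxide cleaves methyl esters under near-neutral conditions that spare the base-labile aryl silyl ether and the pinacol boronate.

Step 17
Reactants: 20 (5S,6S)-5-bromo-6-{2-[(2S,3S)-3-[(3S)-3-(tert-butyldimethylsilyloxy)-4-hydroxy-4-methylpentyl]-3-methyloxiran-2-yl]ethyl}-2,6-dimethylcyclohex-1-en-1-yl trifluoromethanesulfonate; 26 3-[(4,4,5,5-tetramethyl-1,3,2-dioxaborolan-2-yl)methyl]-4-(triisopropylsilyloxy)benzoic acid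
Product: 29 C15 ester of 20 with 26 (C2 enol triflate; 10S,11S-epoxide; O14-TBS; aryl O-TIPS; aryl CH2Bpin), via acid chloride 27 (not isolated), via lithium alkoxide 28 (not isolated)
Conditions: 26, 1-chloro-N,N,2-trimethylprop-1-en-1-amine, CH2Cl2, 0 °C to rt, concentrated; 20, LiN(SiMe3)2, THF, −78 °C; acid chloride added, −78 to 0 °C
Reagents that add atoms: none
Why: Acylation of a tertiary lithium alkoxide with an acid chloride is the standard way to hindered tertiary benzoates, the acid chloride is made under neutral conditions that spare boronate and aryl silyl ether, and deprotonation at −78 °C with lithium as counter-ion should keep the neighbouring O14 silyl group from migrating.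

Step 18
Reactants: 29 C15 ester of 20 with 26 (enol triflate, epoxide, benzylic pinacol boronate)
Product: 30 macrolide: 16-membered ring closed at C1–C2, (6S,7S,10S,11S,14S), 10,11-epoxide, O14-TBS, aryl O-TIPS
Conditions: PdCl2(dppf)·CH2Cl2 (20 mol%), Cs2CO3 (3 equiv), THF/H2O 10:1, 65 °C, slow addition of 29 to a final concentration of 1 mM
Reagents that add atoms: none
Why: Zerovalent palladium, formed in situ from PdCl2(dppf), inserts into the C2–OTf bond, the base converts the benzylic pinacol boronate into its borate, which passes the C1 benzyl group to divalent palladium, and reductive elimination forms C1–C2. The closest known reaction type is the intermolecular Suzuki–Miyaura coupling of primary benzylic boronic esters with alkenyl triflates, run here intramolecularly at high dilution. The 16-membered ring closes by reductive elimination from a 17-membered diorganopalladium chelate, a macrocyclic cross-coupling and not a nucleophilic closure in the Baldwin sense. No stereocentre is created, and position and substitution of the C2=C3 alkene are fixed by the triflate. The step needs oxidative addition at the alkenyl triflate in preference to the C6 bromide, which the unactivated neopentyl secondary C–Br bond secures, and ring closure in preference to oligomerisation, which slow addition into dilute catalyst secures. The base-labile bromohydrin is carried as the epoxide, and the hindered tertiary benzoate, the silyl ethers and the epoxide should be inert to aqueous carbonate at this temperature.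

Step 19
Reactants: 30 macrolide with (10S,11S)-epoxide, O14-TBS, aryl O-TIPS
Product: 31 bis-silyl ether of bromophycolide G: (6S,7S,10R,11S,14S)-10-bromo-11-hydroxy macrolide, O14-TBS, aryl O-TIPS
Conditions: Li2NiBr4, THF, 0 °C to rt; aqueous work-up
Reagents that add atoms: dilithium tetrabromonickelate, [Li+].[Li+].Br[Ni-2](Br)(Br)Br
Why: Li2NiBr4 delivers bromide in SN2 fashion to the less substituted epoxide carbon C10 with inversion, which gives the (10R)-bromide and leaves the (11S)-tertiary alcohol with its C–O bond intact.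

Step 20
Reactants: 31 bis-silyl ether of bromophycolide G
Product: 32 bromophycolide G, (6S,7S,10R,11S,14S)
Conditions: HF·pyridine, pyridine, THF, 0 °C to rt
Reagents that add atoms: none
Why: Fluoride cleaves the secondary alkyl silyl ether and the aryl silyl ether (activated by the para ester) in an acidic medium that avoids epoxide re-formation from the bromohydrin and acyl shift from O15 to O14.

**Compound list**

1 | allyloxy(tert-butyl)dimethylsilane | C=CCO[Si](C)(C)C(C)(C)C | starting material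
2 | 2-methylcyclohex-2-en-1-one | CC1=CCCCC1=O | starting material
3 | [3-(tert-butyldimethylsilyloxy)propyl]diethylborane | CCB(CC)CCCO[Si](C)(C)C(C)(C)C | intermediate
4 | bis[3-(tert-butyldimethylsilyloxy)propyl]zinc | CC(C)(C)[Si](C)(C)OCCC[Zn]CCCO[Si](C)(C)C(C)(C)C | intermediate
5 | (1S)-1-[3-(tert-butyldimethylsilyloxy)propyl]-2-methylcyclohex-2-en-1-ol | CC1=CCCC[C@]1(O)CCCO[Si](C)(C)C(C)(C)C | intermediate
6 | (2S,3S)-3-bromo-2-[3-(tert-butyldimethylsilyloxy)propyl]-2-methylcyclohexan-1-one | O=C1[C@](C)(CCCO[Si](C)(C)C(C)(C)C)[C@@H](Br)CCC1 | intermediate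
7 | lithium (5S,6S)-5-bromo-6-[3-(tert-butyldimethylsilyloxy)propyl]-6-methylcyclohex-1-en-1-olate | C1=C(O[Li])[C@](C)(CCCO[Si](C)(C)C(C)(C)C)[C@@H](Br)CC1 | intermediate
8 | (2S,3S)-3-bromo-2-[3-(tert-butyldimethylsilyloxy)propyl]-2,6-dimethylcyclohexan-1-one (both C6 epimers) | CC1C(=O)[C@](C)(CCCO[Si](C)(C)C(C)(C)C)[C@@H](Br)CC1 | intermediate
9 | potassium (5S,6S)-5-bromo-6-[3-(tert-butyldimethylsilyloxy)propyl]-2,6-dimethylcyclohex-1-en-1-olate | CC1=C(O[K])[C@](C)(CCCO[Si](C)(C)C(C)(C)C)[C@@H](Br)CC1 | intermediate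
10 | (5S,6S)-5-bromo-6-[3-(tert-butyldimethylsilyloxy)propyl]-2,6-dimethylcyclohex-1-en-1-yl trifluoromethanesulfonate | CC1=C(OS(=O)(=O)C(F)(F)F)[C@](C)(CCCO[Si](C)(C)C(C)(C)C)[C@@H](Br)CC1 | intermediate
11 | (5S,6S)-5-bromo-6-(3-hydroxypropyl)-2,6-dimethylcyclohex-1-en-1-yl trifluoromethanesulfonate | CC1=C(OS(=O)(=O)C(F)(F)F)[C@](C)(CCCO)[C@@H](Br)CC1 | intermediate
12 | (5S,6S)-5-bromo-2,6-dimethyl-6-(3-oxopropyl)cyclohex-1-en-1-yl trifluoromethanesulfonate | CC1=C(OS(=O)(=O)C(F)(F)F)[C@](C)(CCC=O)[C@@H](Br)CC1 | intermediate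
13 | (5S,6S)-5-bromo-6-(3-hydroxy-4-methylpent-4-en-1-yl)-2,6-dimethylcyclohex-1-en-1-yl trifluoromethanesulfonate (both carbinol epimers) | CC1=C(OS(=O)(=O)C(F)(F)F)[C@](C)(CCC(O)C(C)=C)[C@@H](Br)CC1 | intermediate
14 | 3-hydroxy-3-methylbutan-2-one | CC(=O)C(C)(C)O | starting material
15 | 3,3-dimethoxy-2-methylbutan-2-ol | COC(C)(OC)C(C)(C)O | intermediate
16 | (5S,6S)-5-bromo-6-{3-[(3-hydroxy-3-methylbut-1-en-2-yl)oxy]-4-methylpent-4-en-1-yl}-2,6-dimethylcyclohex-1-en-1-yl trifluoromethanesulfonate | CC1=C(OS(=O)(=O)C(F)(F)F)[C@](C)(CCC(OC(=C)C(C)(C)O)C(C)=C)[C@@H](Br)CC1 | intermediate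
17 | (5S,6S)-5-bromo-6-[(3E)-8-hydroxy-4,8-dimethyl-7-oxonon-3-en-1-yl]-2,6-dimethylcyclohex-1-en-1-yl trifluoromethanesulfonate | CC1=C(OS(=O)(=O)C(F)(F)F)[C@](C)(CC/C=C(\C)CCC(=O)C(C)(C)O)[C@@H](Br)CC1 | intermediate
18 | (5S,6S)-5-bromo-6-[(3E,7S)-7,8-dihydroxy-4,8-dimethylnon-3-en-1-yl]-2,6-dimethylcyclohex-1-en-1-yl trifluoromethanesulfonate | CC1=C(OS(=O)(=O)C(F)(F)F)[C@](C)(CC/C=C(\C)CC[C@H](O)C(C)(C)O)[C@@H](Br)CC1 | intermediate
19 | (5S,6S)-5-bromo-6-[(3E,7S)-7-(tert-butyldimethylsilyloxy)-8-hydroxy-4,8-dimethylnon-3-en-1-yl]-2,6-dimethylcyclohex-1-en-1-yl trifluoromethanesulfonate | CC1=C(OS(=O)(=O)C(F)(F)F)[C@](C)(CC/C=C(\C)CC[C@H](O[Si](C)(C)C(C)(C)C)C(C)(C)O)[C@@H](Br)CC1 | intermediate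
20 | (5S,6S)-5-bromo-6-{2-[(2S,3S)-3-[(3S)-3-(tert-butyldimethylsilyloxy)-4-hydroxy-4-methylpentyl]-3-methyloxiran-2-yl]ethyl}-2,6-dimethylcyclohex-1-en-1-yl trifluoromethanesulfonate | CC1=C(OS(=O)(=O)C(F)(F)F)[C@](C)(CC[C@@H]2O[C@@]2(C)CC[C@H](O[Si](C)(C)C(C)(C)C)C(C)(C)O)[C@@H](Br)CC1 | intermediate
21 | methyl 4-hydroxy-3-methylbenzoate | COC(=O)c1ccc(O)c(C)c1 | starting material
22 | methyl 3-methyl-4-(triisopropylsilyloxy)benzoate | COC(=O)c1ccc(O[Si](C(C)C)(C(C)C)C(C)C)c(C)c1 | intermediate
23 | methyl 3-(bromomethyl)-4-(triisopropylsilyloxy)benzoate | COC(=O)c1ccc(O[Si](C(C)C)(C(C)C)C(C)C)c(CBr)c1 | intermediate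
24 | bis(pinacolato)diboron | CC1(C)OB(OC1(C)C)B1OC(C)(C)C(C)(C)O1 | starting material
25 | methyl 3-[(4,4,5,5-tetramethyl-1,3,2-dioxaborolan-2-yl)methyl]-4-(triisopropylsilyloxy)benzoate | COC(=O)c1ccc(O[Si](C(C)C)(C(C)C)C(C)C)c(CB2OC(C)(C)C(C)(C)O2)c1 | intermediate
26 | 3-[(4,4,5,5-tetramethyl-1,3,2-dioxaborolan-2-yl)methyl]-4-(triisopropylsilyloxy)benzoic acid | OC(=O)c1ccc(O[Si](C(C)C)(C(C)C)C(C)C)c(CB2OC(C)(C)C(C)(C)O2)c1 | intermediate
27 | 3-[(4,4,5,5-tetramethyl-1,3,2-dioxaborolan-2-yl)methyl]-4-(triisopropylsilyloxy)benzoyl chloride | ClC(=O)c1ccc(O[Si](C(C)C)(C(C)C)C(C)C)c(CB2OC(C)(C)C(C)(C)O2)c1 | intermediate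
28 | lithium alkoxide of 20 at O15, (6S,7S,10S,11S,14S) | CC1=C(OS(=O)(=O)C(F)(F)F)[C@](C)(CC[C@@H]2O[C@@]2(C)CC[C@H](O[Si](C)(C)C(C)(C)C)C(C)(C)O[Li])[C@@H](Br)CC1 | intermediate
29 | (3S)-3-(tert-butyldimethylsilyloxy)-5-[(2S,3S)-3-{2-[(1S,6S)-6-bromo-1,3-dimethyl-2-(trifluoromethanesulfonyloxy)cyclohex-2-en-1-yl]ethyl}-2-methyloxiran-2-yl]-2-methylpentan-2-yl 3-[(4,4,5,5-tetramethyl-1,3,2-dioxaborolan-2-yl)methyl]-4-(triisopropylsilyloxy)benzoate | CC1=C(OS(=O)(=O)C(F)(F)F)[C@](C)(CC[C@@H]4O[C@@]4(C)CC[C@H](O[Si](C)(C)C(C)(C)C)C(C)(C)OC(=O)c2ccc(O[Si](C(C)C)(C(C)C)C(C)C)c(CB3OC(C)(C)C(C)(C)O3)c2)[C@@H](Br)CC1 | intermediate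
30 | 16-membered macrolide closed at C1–C2, (6S,7S,10S,11S,14S)-6-bromo-10,11-epoxide, O14-TBS, aryl O-TIPS | CC1=C(Cc2cc3ccc2O[Si](C(C)C)(C(C)C)C(C)C)[C@](C)(CC[C@@H]4O[C@@]4(C)CC[C@H](O[Si](C)(C)C(C)(C)C)C(C)(C)OC3=O)[C@@H](Br)CC1 | intermediate
31 | O14-TBS, aryl O-TIPS bis-silyl ether of bromophycolide G, (6S,7S,10R,11S,14S) | CC1=C2Cc3cc(ccc3O[Si](C(C)C)(C(C)C)C(C)C)C(=O)OC(C)(C)[C@@H](O[Si](C)(C)C(C)(C)C)CC[C@](C)(O)[C@H](Br)CC[C@]2(C)[C@@H](Br)CC1 | intermediate
32 | bromophycolide G, (6S,7S,10R,11S,14S) | CC1=C2Cc3cc(ccc3O)C(=O)OC(C)(C)[C@@H](O)CC[C@](C)(O)[C@H](Br)CC[C@]2(C)[C@@H](Br)CC1 | target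

**Step count and risks**

Total step count: 20. Longest linear sequence: 15 steps (steps 1–7, 9–12, 17–20).

Steps most likely to fail:

1. Step 2. The 1,2-shift of the unactivated primary alkyl group may be slower than capture of the bromonium ion by the carbinol oxygen (epoxide formation), by the silyl ether oxygen (cyclic ether with loss of silyl) or by bromide, and migration of the ring C2–C3 bond (ring contraction) is a further leak. The fallback changes the migrating group to an alkenyl group of higher migratory aptitude; it sets out from 2 and comes back at 6. Hydrozirconation of tert-butyldimethyl(prop-2-yn-1-yloxy)silane with Cp2Zr(H)Cl should give chlorobis(cyclopentadienyl)[(1E)-3-(tert-butyldimethylsilyloxy)prop-1-en-1-yl]zirconium F1, and Me2Zn converts it into methyl[(1E)-3-(tert-butyldimethylsilyloxy)prop-1-en-1-yl]zinc F2. Addition of F2 to 2 under the same Ti(OiPr)4/ligand control should give (1S)-1-[(1E)-3-(tert-butyldimethylsilyloxy)prop-1-en-1-yl]-2-methylcyclohex-2-en-1-ol F3. NBS then triggers the semipinacol shift of the alkenyl group to (2S,3S)-3-bromo-2-[(1E)-3-(tert-butyldimethylsilyloxy)prop-1-en-1-yl]-2-methylcyclohexan-1-one F4. Diimide (2-nitrobenzenesulfonohydrazide, Et3N) saturates the disubstituted alkene without touching the C–Br bond and gives 6.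

2. Step 17. Acylation of the crowded tertiary alkoxide may be slow enough for the silyl group to shift from O14 to O15 (ester then forms on the wrong oxygen) or for the alkoxide to open the epoxide. The fallback acylates the tertiary hydroxyl while C14 is a ketone, where no silyl neighbour exists and the carbinol is less hindered; it sets out from 18 and comes back at 29. ent-Shi epoxidation of 18 should give the epoxy diol (5S,6S)-5-bromo-6-{2-[(2S,3S)-3-[(3S)-3,4-dihydroxy-4-methylpentyl]-3-methyloxiran-2-yl]ethyl}-2,6-dimethylcyclohex-1-en-1-yl trifluoromethanesulfonate F5. Dess–Martin oxidation of the secondary alcohol gives the epoxy ketol (5S,6S)-5-bromo-6-{2-[(2S,3S)-3-(4-hydroxy-4-methyl-3-oxopentyl)-3-methyloxiran-2-yl]ethyl}-2,6-dimethylcyclohex-1-en-1-yl trifluoromethanesulfonate F6. Carbodiimide coupling with 26 (EDC·HCl, DMAP, CH2Cl2) gives the C15 keto ester of F6 with 26 F7. (R)-CBS reduction with catecholborane gives the (14S)-hydroxy ester F8, and TBSCl/imidazole in DMF silylates O14 to give 29. The order keeps the ketone away from the dioxirane step and the boron away from KHSO5.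

3. Step 18. Protodeboronation of the benzylic boronate and intermolecular coupling may outpace closure of the large ring at the hindered tetrasubstituted triflate. The fallback reverses the roles of the two carbons; it sets out from 20 and 22 and comes back at 30. Miyaura borylation of the enol triflate of 20 (24, PdCl2(dppf), KOAc, dioxane, 80 °C) should give the alkenyl pinacol boronate of 20 (Bpin at C2 in place of OTf) F9. Me3SnOH hydrolysis of 22 gives 3-methyl-4-(triisopropylsilyloxy)benzoic acid F10, and NBS/AIBN gives 3-(bromomethyl)-4-(triisopropylsilyloxy)benzoic acid F11. 1-Chloro-N,N,2-trimethylprop-1-en-1-amine converts F11 into 3-(bromomethyl)-4-(triisopropylsilyloxy)benzoyl chloride F12. LiN(SiMe3)2 converts F9 into its lithium alkoxide at O15 F13, which is acylated by F12 to the C15 ester of F9 with F11 F14. PdCl2(dppf)/Cs2CO3 in THF/H2O at high dilution then joins the benzylic bromide to the alkenyl boronate, closing the same C1–C2 bond to give 30.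

Further compounds
F1 | step 2 | chlorobis(cyclopentadienyl)[(1E)-3-(tert-butyldimethylsilyloxy)prop-1-en-1-yl]zirconium | Cl[Zr](/C=C/CO[Si](C)(C)C(C)(C)C)(C1C=CC=C1)C1C=CC=C1
F2 | step 2 | methyl[(1E)-3-(tert-butyldimethylsilyloxy)prop-1-en-1-yl]zinc | C[Zn]/C=C/CO[Si](C)(C)C(C)(C)C
F3 | step 2 | (1S)-1-[(1E)-3-(tert-butyldimethylsilyloxy)prop-1-en-1-yl]-2-methylcyclohex-2-en-1-ol | CC1=CCCC[C@]1(O)/C=C/CO[Si](C)(C)C(C)(C)C
F4 | step 2 | (2S,3S)-3-bromo-2-[(1E)-3-(tert-butyldimethylsilyloxy)prop-1-en-1-yl]-2-methylcyclohexan-1-one | O=C1[C@](C)(/C=C/CO[Si](C)(C)C(C)(C)C)[C@@H](Br)CCC1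
F5 | step 17 | (5S,6S)-5-bromo-6-{2-[(2S,3S)-3-[(3S)-3,4-dihydroxy-4-methylpentyl]-3-methyloxiran-2-yl]ethyl}-2,6-dimethylcyclohex-1-en-1-yl trifluoromethanesulfonate | CC1=C(OS(=O)(=O)C(F)(F)F)[C@](C)(CC[C@@H]2O[C@@]2(C)CC[C@H](O)C(C)(C)O)[C@@H](Br)CC1
F6 | step 17 | (5S,6S)-5-bromo-6-{2-[(2S,3S)-3-(4-hydroxy-4-methyl-3-oxopentyl)-3-methyloxiran-2-yl]ethyl}-2,6-dimethylcyclohex-1-en-1-yl trifluoromethanesulfonate | CC1=C(OS(=O)(=O)C(F)(F)F)[C@](C)(CC[C@@H]2O[C@@]2(C)CCC(=O)C(C)(C)O)[C@@H](Br)CC1
F7 | step 17 | C15 ester of F6 with 26 (C14 ketone, 10S,11S-epoxide, aryl CH2Bpin, aryl O-TIPS) | CC1=C(OS(=O)(=O)C(F)(F)F)[C@](C)(CC[C@@H]4O[C@@]4(C)CCC(=O)C(C)(C)OC(=O)c2ccc(O[Si](C(C)C)(C(C)C)C(C)C)c(CB3OC(C)(C)C(C)(C)O3)c2)[C@@H](Br)CC1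
F8 | step 17 | (14S)-hydroxy C15 ester (29 without the O14 silyl group) | CC1=C(OS(=O)(=O)C(F)(F)F)[C@](C)(CC[C@@H]4O[C@@]4(C)CC[C@H](O)C(C)(C)OC(=O)c2ccc(O[Si](C(C)C)(C(C)C)C(C)C)c(CB3OC(C)(C)C(C)(C)O3)c2)[C@@H](Br)CC1
F9 | step 18 | alkenyl pinacol boronate of 20 (Bpin at C2 in place of OTf), (6S,7S,10S,11S,14S) | CC1=C(B2OC(C)(C)C(C)(C)O2)[C@](C)(CC[C@@H]3O[C@@]3(C)CC[C@H](O[Si](C)(C)C(C)(C)C)C(C)(C)O)[C@@H](Br)CC1
F10 | step 18 | 3-methyl-4-(triisopropylsilyloxy)benzoic acid | Cc1cc(C(=O)O)ccc1O[Si](C(C)C)(C(C)C)C(C)C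
F11 | step 18 | 3-(bromomethyl)-4-(triisopropylsilyloxy)benzoic acid | BrCc1cc(C(=O)O)ccc1O[Si](C(C)C)(C(C)C)C(C)C
F12 | step 18 | 3-(bromomethyl)-4-(triisopropylsilyloxy)benzoyl chloride | BrCc1cc(C(=O)Cl)ccc1O[Si](C(C)C)(C(C)C)C(C)C
F13 | step 18 | lithium alkoxide of F9 at O15 | CC1=C(B2OC(C)(C)C(C)(C)O2)[C@](C)(CC[C@@H]3O[C@@]3(C)CC[C@H](O[Si](C)(C)C(C)(C)C)C(C)(C)O[Li])[C@@H](Br)CC1
F14 | step 18 | C15 ester of F9 with F11 (alkenyl Bpin, benzylic bromide) | CC1=C(B2OC(C)(C)C(C)(C)O2)[C@](C)(CC[C@@H]4O[C@@]4(C)CC[C@H](O[Si](C)(C)C(C)(C)C)C(C)(C)OC(=O)c3ccc(O[Si](C(C)C)(C(C)C)C(C)C)c(CBr)c3)[C@@H](Br)CC1
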